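Remark on the chemistry: the target has no stereocentre, so flavanone 19 is made and used as the racemate. Compounds 1, 6, 7 and 17 are taken as commercial. Compound numbers refer to the list after the steps.

## Analysis of the target

The target 21 is a flavone, C19H18O9: benzo ring A is fused to the 4-pyranone ring C (O1, C2, C3, C4=O, C4a, C8a), and ring B sits on C2. Ring A bears no hydrogen; it carries a free hydroxyl at C5, hydrogen-bonded to the C4 carbonyl, and methoxy groups at C6, C7 and C8. Ring B is a 2',5'-hydroquinone with a methoxy group at C4', so C3, C3' and C6' are the only CH positions. There is no stereocentre; the one centre met on the way (C2 of 19) is racemic and is erased when the C2–C3 double bond is introduced. The ring B hydroquinone is easily oxidised to a quinone, above all in base, and the methyl ethers of ring A are open to Lewis-acid dealkylation. The difficulty lies in telling seven oxygens apart (three free, four methylated) and in closing ring C onto a fully substituted, crowded ring A. The strategy rests on one feature: C4 is an aryl ketone carbon on C4a, and C3 is the CH terminus of the unit O1–C2(ring B)=C3, so an aroyl radical on ring A can reach C3 through a six-membered transition state.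

## Retrosynthetic reasoning

**21 from 20.** The two O–benzyl bonds of ring B and the O–methyl bond at C5 are cut last. The 5-methoxy group is the only methyl ether peri to the C4 carbonyl, so a boron Lewis acid bound to that carbonyl can single it out, and the same reagent removes benzyl ethers. Everything before this step then runs on a fully alkylated compound that cannot oxidise to a quinone.

**20 from 19.** The C2=C3 double bond is taken back to the flavanone. A radical ring closure ending in hydrogen transfer delivers this oxidation level, and dehydrogenation next to the ketone is routine. It also removes the C2 stereocentre, so no stereocontrol is needed anywhere.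

**19 from 18 (key disconnection).** The C3–C4 bond is cut. This leaves an aroyl radical precursor on ring A and a 1-arylvinyl aryl ether, that is, O1–C2 and the C2–ring B bond already in place. Cutting here rather than at O1–C2 or C4–C4a keeps the ring closure neutral and does not ask the crowded ring A to act as a nucleophile. The forward reaction has to close ring C in the 6-endo mode and outrun direct reduction of the radical.

**18 from 16, and 16 from 14.** The C(=O)–Se bond is made from a carboxylate, and the carboxyl carbon from an aryl bromide through aryllithium 15. The carboxyl group is kept as the lithium salt 16 throughout. Protonating it would place a carboxylic acid next to the electron-rich enol ether and invite intramolecular Markovnikov addition of the acid across the double bond. Bromine is the placeholder because no carboxyl derivative would survive the methylenation that builds the enol ether, whereas an aryl bromide does.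

**14 from 13.** The enol ether C=CH2 is traced to an ester C=O by carbonyl methylenation. O1–C2 is then made by plain O-acylation. The other option, metal-catalysed addition of a hindered phenol to an arylalkyne, would have to contend with the ortho-benzyloxy group of ring B, which can itself attack an activated triple bond.

**13 from 11 and 5.** The ester C–O bond is cut. This joins ring A and ring B, each with all its oxygens already in place.

**5 from 4, and 4 from 1.** The C–Br bond and then the phenolic C–O bond are cut. The two ring CH positions of 1 are equivalent by symmetry, so metalation and oxidation can give only 4. Phenol 4 has a single CH left, ortho to the hydroxyl group, so the bromine can go only there.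

**11 from 10, 10 from 8, and 8 from 6 and 7.** The carboxyl group comes from a formyl group, and the formyl C–C bond is made by electrophilic substitution para to the methoxy group of 8, the most activated free position. The two benzyl groups of 8 both come from 7, one for each phenol of 6. Benzyl ethers are chosen because they are inert to the methylenation, the lithiation and the radical step, and fall in the same operation as the 5-methyl ether.

## Alternatives that were turned down

**Alternative 1: ring B by cycloaddition.** Ring B is cut at C1'–C2' and C5'–C6' into 2-ethynyl-5,6,7,8-tetramethoxy-4H-chromen-4-one (A2) and 4-methoxy-2-(trimethylsilyloxy)furan (A3). In the forward step the furan of A3 adds [4+2] to the alkyne of A2, the oxygen bridge opens at the siloxy-bearing bridgehead, and tautomerisation gives the free hydroquinone 2-(2,5-dihydroxy-4-methoxyphenyl)-5,6,7,8-tetramethoxy-4H-chromen-4-one (A1).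
- For: ring B is built with all three oxygens placed by the polarity of the two partners. The hydroquinone arrives unprotected, so no benzyl ethers are needed. On protecting-group economy and convergence this is stronger than the chosen route.
- Against: the alkyne of A2 is activated only vinylogously through the chromone, so heat is needed. Under heat A3, a moisture-sensitive ketene acetal, is prone to stepwise vinylogous Michael addition that stops at a butenolide, and to desilylation. A2 needs its own multistep synthesis from a ring A acetophenone. A1 still needs the chelation-controlled 5-demethylation, now on an unprotected hydroquinone.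
- Comparison: the chosen route takes ring B intact from 6 and places its one uncertain step in an intramolecular closure whose regiochemistry is fixed by structure. Here the uncertain step is intermolecular and has both regiochemical and chemoselectivity questions. Step count is no lower.

**Alternative 2: ring A by squarate ring expansion.** Ring A is cut at C8–C8a, and earlier at C4a–C5, back to 4-{6-[2,5-bis(benzyloxy)-4-methoxyphenyl]-4-oxo-4H-pyran-3-yl}-4-hydroxy-2,3-dimethoxycyclobut-2-en-1-one (A5), the adduct of a metallated pyranone and a squaric ester. On heating, A5 opens to a vinylketene, the ketene carbon bonds to the CH carbon next to the pyranone oxygen, and tautomerisation gives 2-[2,5-bis(benzyloxy)-4-methoxyphenyl]-5,8-dihydroxy-6,7-dimethoxy-4H-chromen-4-one (A4).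
- For: all four oxygens of ring A arrive in one step. The 5-hydroxyl is free and hydrogen-bonded, so the 8-hydroxyl can be methylated alone and no final demethylation is needed. On that point it is stronger than the chosen route, which must rely on selective cleavage in step 12.
- Against: A5 needs a pyranone metallated next to its carbonyl, a ring that is itself a Michael acceptor and opens with nucleophiles. The aryl pyranone has to be built first. A4 is an electron-rich para-hydroquinone that oxidises readily to the 5,8-quinone. Methylation and debenzylation still follow, and the sequence is longer.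
- Comparison: the chosen route uses both rings from commercial arenes and needs no organometallic on a sensitive heterocycle.

**Alternative 3: ring C by Friedel–Crafts acylation.** The C4–C4a bond is cut back to (Z)-3-[2,5-bis(benzyloxy)-4-methoxyphenyl]-3-(2,3,4,5-tetramethoxyphenoxy)prop-2-enoic acid (A7). Its activated carboxyl group acylates the only free carbon of the phenoxy ring and gives 2-[2,5-bis(benzyloxy)-4-methoxyphenyl]-5,6,7,8-tetramethoxy-4H-chromen-4-one (A6). A6 is the same compound as 20 of the chosen route.
- For: simple ionic chemistry with unambiguous regiochemistry. A6 is reached directly at the flavone oxidation level, so no dehydrogenation is needed, and no tin or selenium is used. A7 should come quickly from 4 by conjugate addition to an arylpropiolate. In step count and reagent simplicity it is as strong as or stronger than the chosen route.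
- Against: the activation is strongly acidic, and A7 is an enol ether that can hydrolyse or revert under acid. Only the Z isomer can close onto ring A to A6; the E isomer can acylate ring B to an indenone. The benzyl ethers on electron-rich ring B can cleave or migrate, and the site of attack is flanked by two oxygen substituents.
- Comparison: the chosen route closes the ring under neutral conditions that threaten neither the enol ether nor the benzyl ethers, and the ring size is fixed by alkene substitution and not by alkene geometry.

Key step: step 10

## Route

Step 1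
Reactants: 1 1,2,3,4-tetramethoxybenzene
Product: 4 2,3,4,5-tetramethoxyphenol, via 2,3,4,5-tetramethoxyphenyllithium 2 (not isolated), via dimethyl 2,3,4,5-tetramethoxyphenylboronate 3 (not isolated)
Conditions: n-BuLi, TMEDA, THF, 0 °C → rt; B(OMe)3, −78 °C → rt; then AcOH, 30% H2O2, 0 °C → rt
Reagents that add atoms: hydrogen peroxide, OO
Why: Directed ortho-metalation next to a methoxy group (the two CH positions of 1 are equivalent by symmetry, so only one aryllithium can form), borylation and oxidative boron-to-oxygen migration should give the phenol in one flask; this is the standard lithiation–borylation–oxidation of alkoxyarenes.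

Step 2
Reactants: 4 2,3,4,5-tetramethoxyphenol
Product: 5 2-bromo-3,4,5,6-tetramethoxyphenol
Conditions: NBS, CH2Cl2, −78 → 0 °C, dark
Reagents that add atoms: N-bromosuccinimide, O=C1CCC(=O)N1Br
Why: Electrophilic aromatic bromination; the only unsubstituted ring carbon of 4 is ortho to the hydroxyl group, so the position is fixed, and the cold anhydrous medium should keep the electron-rich phenol from being oxidised.

Step 3
Reactants: 6 2-methoxyhydroquinone; 7 benzyl bromide
Product: 8 1,4-bis(benzyloxy)-2-methoxybenzene
Conditions: BnBr (2.2 equiv), K2CO3, DMF, 50 °C, under N2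
Reagents that add atoms: benzyl bromide (second equivalent), BrCc1ccccc1
Why: Twofold Williamson etherification; each of the two phenoxides of 6 takes up one benzyl group, so two equivalents of 7 are consumed, and excluding air keeps the hydroquinone from oxidising before it is alkylated.

Step 4
Reactants: 8 1,4-bis(benzyloxy)-2-methoxybenzene
Product: 10 2,5-bis(benzyloxy)-4-methoxybenzaldehyde, via benzylidene-dimethyliminium dichlorophosphate 9 (not isolated)
Conditions: POCl3, DMF, 0 → 60 °C; then aq NaOAc
Reagents that add atoms: N,N-dimethylformamide, CN(C)C=O; water, O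
Why: Vilsmeier–Haack formylation; of the three free positions of 8 the one para to the methoxy group and ortho to a benzyloxy group is the most activated and least hindered, as in 1,2,4-trialkoxybenzenes generally, and iminium salt 9 is hydrolysed on work-up.

Step 5
Reactants: 10 2,5-bis(benzyloxy)-4-methoxybenzaldehyde
Product: 11 2,5-bis(benzyloxy)-4-methoxybenzoic acid
Conditions: NaClO2, NaH2PO4, 2-methyl-2-butene, t-BuOH/THF/H2O, 0 °C → rt
Reagents that add atoms: sodium chlorite, [Na+].[O-]Cl=O
Why: Pinnick oxidation; chlorite oxidises the aldehyde without touching the benzyl ethers, and the alkene scavenger removes hypochlorous acid before it can chlorinate the electron-rich ring.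

Step 6
Reactants: 11 2,5-bis(benzyloxy)-4-methoxybenzoic acid; 5 2-bromo-3,4,5,6-tetramethoxyphenol
Product: 13 2-bromo-3,4,5,6-tetramethoxyphenyl 2,5-bis(benzyloxy)-4-methoxybenzoate, via 2,5-bis(benzyloxy)-4-methoxybenzoyl chloride 12 (not isolated)
Conditions: (COCl)2, cat. DMF, CH2Cl2, 0 °C → rt, evaporate; then 5, Et3N, DMAP, CH2Cl2, 0 °C → rt
Reagents that add atoms: none
Why: Acyl chloride formation followed by DMAP-catalysed O-acylation; the acyl chloride is used because phenol 5 is flanked by bromine and methoxy and would be a poor partner in a carbodiimide coupling.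

Step 7
Reactants: 13 2-bromo-3,4,5,6-tetramethoxyphenyl 2,5-bis(benzyloxy)-4-methoxybenzoate
Product: 14 1,4-bis(benzyloxy)-2-[1-(2-bromo-3,4,5,6-tetramethoxyphenoxy)ethenyl]-5-methoxybenzene
Conditions: Cp2Ti(μ-Cl)(μ-CH2)AlMe2 (Tebbe reagent), cat. pyridine, THF/toluene, −40 °C → rt; aq NaOH quench; basic alumina
Reagents that add atoms: Cp2Ti(μ-Cl)(μ-CH2)AlMe2 (Tebbe reagent), [cH-]1cccc1.[cH-]1cccc1.C[Al-]1(C)C[Ti+2][Cl+]1
Why: Tebbe methylenation of an ester carbonyl ([2+2] addition of the titanium methylidene Cp2Ti=CH2 to C=O, then cycloreversion); aryl benzoates are standard substrates for conversion into 1-arylvinyl aryl ethers, and the aryl bromide, benzyl ethers and methyl ethers are inert. Basic work-up and basic alumina protect the acid-labile enol ether.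

Step 8
Reactants: 14 1,4-bis(benzyloxy)-2-[1-(2-bromo-3,4,5,6-tetramethoxyphenoxy)ethenyl]-5-methoxybenzene
Product: 16 lithium 2-{[1-(2,5-bis(benzyloxy)-4-methoxyphenyl)ethenyl]oxy}-3,4,5,6-tetramethoxybenzoate, via ring A aryllithium 15 (not isolated)
Conditions: n-BuLi, THF, −78 °C, 10 min; CO2 (gas), −78 °C → rt; evaporate, triturate with pentane (no acid)
Reagents that add atoms: n-butyllithium, [Li]CCCC; carbon dioxide, O=C=O
Why: Bromine–lithium exchange at −78 °C is much faster than deprotonation of the benzylic ether positions or addition to the styrene-type double bond, and the aryllithium is then carboxylated. The product is kept as its lithium salt because a free carboxylic acid ortho to the enol ether would add across it.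

Step 9
Reactants: 16 lithium 2-{[1-(2,5-bis(benzyloxy)-4-methoxyphenyl)ethenyl]oxy}-3,4,5,6-tetramethoxybenzoate; 17 diphenyl diselenide
Product: 18 Se-phenyl 2-{[1-(2,5-bis(benzyloxy)-4-methoxyphenyl)ethenyl]oxy}-3,4,5,6-tetramethoxybenzenecarboselenoate
Conditions: PBu3, THF/CH2Cl2, 0 °C → rt; aq NaHCO3 work-up; Et3N-treated silica
Reagents that add atoms: none
Why: Phosphine–diselenide redox condensation (Mukaiyama type): the carboxylate attacks the selenophosphonium ion formed from PBu3 and 17, and benzeneselenolate then displaces Bu3P=O from the acyloxyphosphonium ion. Starting from the salt means no proton source (neither a carboxylic acid nor benzeneselenol) is present to add to the enol ether.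

Step 10
Reactants: 18 Se-phenyl 2-{[1-(2,5-bis(benzyloxy)-4-methoxyphenyl)ethenyl]oxy}-3,4,5,6-tetramethoxybenzenecarboselenoate
Product: 19 (±)-2-[2,5-bis(benzyloxy)-4-methoxyphenyl]-5,6,7,8-tetramethoxy-2,3-dihydro-4H-chromen-4-one
Conditions: Bu3SnH, AIBN (syringe pump, 6 h), degassed benzene, 80 °C, 0.01 M
Reagents that add atoms: none
Why: AIBN-derived radicals generate Bu3Sn•, which attacks selenium of 18 and releases the aroyl radical at the future C4 together with Bu3SnSePh. This aroyl radical is a σ-radical that should not lose CO at 80 °C, since that would give an aryl radical. It adds to the unsubstituted CH2 terminus (future C3) of the 1-arylvinyl ether, forming C3–C4 and closing ring C in the 6-endo-trig mode; the 5-exo mode would need attack at the fully substituted carbon bearing O1 and ring B and would give a primary radical. The adduct radical at C2 is stabilised by O1 and by ring B, which should make the addition fast and irreversible, and it takes hydrogen from Bu3SnH to give 19 and the chain-carrying Bu3Sn•. The closest known reaction type is the stannane-mediated cyclisation of acyl radicals from phenyl selenoesters onto 1,1-disubstituted alkenes, which takes the endo course for the same reason. C2 is the only new stereocentre; nothing controls it, since hydrogen is delivered to either face of a planar radical, so 19 is racemic and the centre disappears in step 11. The selectivities needed are endo over exo closure, secured by the alkene substitution, and cyclisation over direct reduction of the aroyl radical, secured by high dilution and slow addition of the stannane. The medium is neutral, so the acid-labile enol ether of 18 and the benzyl ethers are not at risk.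

Step 11
Reactants: 19 (±)-2-[2,5-bis(benzyloxy)-4-methoxyphenyl]-5,6,7,8-tetramethoxy-2,3-dihydro-4H-chromen-4-one
Product: 20 2-[2,5-bis(benzyloxy)-4-methoxyphenyl]-5,6,7,8-tetramethoxy-4H-chromen-4-one
Conditions: I2 (cat.), DMSO, 120 °C
Reagents that add atoms: none
Why: Iodine-mediated dehydrogenation of a flavanone (iodination at C3 through the enol and loss of HI, with DMSO re-oxidising the iodide); this is the standard flavanone-to-flavone conversion and removes the C2 stereocentre.

Step 12
Reactants: 20 2-[2,5-bis(benzyloxy)-4-methoxyphenyl]-5,6,7,8-tetramethoxy-4H-chromen-4-one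
Product: 21 2-(2,5-dihydroxy-4-methoxyphenyl)-5-hydroxy-6,7,8-trimethoxy-4H-chromen-4-one
Conditions: BCl3, pentamethylbenzene, CH2Cl2, −78 °C → 0 °C; MeOH quench; degassed aqueous work-up
Reagents that add atoms: none
Why: Lewis-acid ether cleavage: BCl3 removes aryl benzyl ethers at low temperature, with pentamethylbenzene trapping the benzyl cation so that it cannot alkylate ring B. On warming, boron bound to the C4 carbonyl should cleave only the peri 5-methoxy group through a six-membered chelate, leaving the non-chelated methyl ethers at C6, C7, C8 and C4'.

## Compound list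

1 | 1,2,3,4-tetramethoxybenzene | COc1ccc(OC)c(OC)c1OC | starting material
2 | (2,3,4,5-tetramethoxyphenyl)lithium | [Li]c1cc(OC)c(OC)c(OC)c1OC | intermediate (not isolated)
3 | dimethyl (2,3,4,5-tetramethoxyphenyl)boronate | COB(OC)c1cc(OC)c(OC)c(OC)c1OC | intermediate (not isolated)
4 | 2,3,4,5-tetramethoxyphenol | Oc1cc(OC)c(OC)c(OC)c1OC | intermediate
5 | 2-bromo-3,4,5,6-tetramethoxyphenol | Oc1c(Br)c(OC)c(OC)c(OC)c1OC | intermediate
6 | 2-methoxyhydroquinone | COc1cc(O)ccc1O | starting material
7 | benzyl bromide | BrCc1ccccc1 | starting material
8 | 1,4-bis(benzyloxy)-2-methoxybenzene | COc1cc(OCc2ccccc2)ccc1OCc1ccccc1 | intermediate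
9 | [2,5-bis(benzyloxy)-4-methoxybenzylidene]dimethyliminium dichlorophosphate | C[N+](C)=Cc1cc(OCc2ccccc2)c(OC)cc1OCc1ccccc1.[O-]P(Cl)(Cl)=O | intermediate (not isolated)
10 | 2,5-bis(benzyloxy)-4-methoxybenzaldehyde | COc1cc(OCc2ccccc2)c(C=O)cc1OCc1ccccc1 | intermediate
11 | 2,5-bis(benzyloxy)-4-methoxybenzoic acid | COc1cc(OCc2ccccc2)c(C(=O)O)cc1OCc1ccccc1 | intermediate
12 | 2,5-bis(benzyloxy)-4-methoxybenzoyl chloride | COc1cc(OCc2ccccc2)c(C(Cl)=O)cc1OCc1ccccc1 | intermediate (not isolated)
13 | 2-bromo-3,4,5,6-tetramethoxyphenyl 2,5-bis(benzyloxy)-4-methoxybenzoate | COc1cc(OCc2ccccc2)c(C(=O)Oc2c(Br)c(OC)c(OC)c(OC)c2OC)cc1OCc1ccccc1 | intermediate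
14 | 1,4-bis(benzyloxy)-2-[1-(2-bromo-3,4,5,6-tetramethoxyphenoxy)ethenyl]-5-methoxybenzene | COc1cc(OCc2ccccc2)c(C(=C)Oc2c(Br)c(OC)c(OC)c(OC)c2OC)cc1OCc1ccccc1 | intermediate
15 | (2-{[1-(2,5-bis(benzyloxy)-4-methoxyphenyl)ethenyl]oxy}-3,4,5,6-tetramethoxyphenyl)lithium | COc1cc(OCc2ccccc2)c(C(=C)Oc2c([Li])c(OC)c(OC)c(OC)c2OC)cc1OCc1ccccc1 | intermediate (not isolated)
16 | lithium 2-{[1-(2,5-bis(benzyloxy)-4-methoxyphenyl)ethenyl]oxy}-3,4,5,6-tetramethoxybenzoate | COc1cc(OCc2ccccc2)c(C(=C)Oc2c(C(=O)[O-])c(OC)c(OC)c(OC)c2OC)cc1OCc1ccccc1.[Li+] | intermediate
17 | diphenyl diselenide | c1ccc(cc1)[Se][Se]c1ccccc1 | starting material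
18 | Se-phenyl 2-{[1-(2,5-bis(benzyloxy)-4-methoxyphenyl)ethenyl]oxy}-3,4,5,6-tetramethoxybenzenecarboselenoate | COc1c(OC)c(OC)c(C(=O)[Se]c2ccccc2)c(OC(=C)c2cc(OCc3ccccc3)c(OC)cc2OCc2ccccc2)c1OC | intermediate
19 | (±)-2-[2,5-bis(benzyloxy)-4-methoxyphenyl]-5,6,7,8-tetramethoxy-2,3-dihydro-4H-chromen-4-one (racemic at C2) | COc1cc(OCc2ccccc2)c(C2CC(=O)c3c(OC)c(OC)c(OC)c(OC)c3O2)cc1OCc1ccccc1 | intermediate
20 | 2-[2,5-bis(benzyloxy)-4-methoxyphenyl]-5,6,7,8-tetramethoxy-4H-chromen-4-one | COc1cc(OCc2ccccc2)c(-c2cc(=O)c3c(OC)c(OC)c(OC)c(OC)c3o2)cc1OCc1ccccc1 | intermediate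
21 | 2-(2,5-dihydroxy-4-methoxyphenyl)-5-hydroxy-6,7,8-trimethoxy-4H-chromen-4-one | COc1cc(O)c(-c2cc(=O)c3c(O)c(OC)c(OC)c(OC)c3o2)cc1O | target

## Step count and risks

Total step count: 12. Longest linear sequence: 10 steps (steps 3 to 12, from 6); the ring A branch (steps 1 and 2) joins at step 6.

**Step 10 (key step).**
- Risk: the aroyl radical may take hydrogen from the stannane before it cyclises. Addition of a nucleophilic acyl radical to an electron-rich enol ether is polarity-mismatched. The methoxy group next to O1 may also hold the vinyl ether in rotamers that turn the CH2 terminus away from the radical. The stabilised C2 radical may in turn abstract hydrogen slowly at the low stannane concentration that the first problem calls for, which would break the chain.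
- Fallback: give up the radical closure and build ring C from a chalcone, setting out from 4 and 10 and returning at 20. Phenol 4 is C-acetylated at its only free position (Ac2O, BF3·OEt2, 80 °C) to give 1-(2-hydroxy-3,4,5,6-tetramethoxyphenyl)ethan-1-one F1. Claisen–Schmidt condensation of F1 with 10 (KOH, EtOH, rt) gives (E)-3-[2,5-bis(benzyloxy)-4-methoxyphenyl]-1-(2-hydroxy-3,4,5,6-tetramethoxyphenyl)prop-2-en-1-one F2. Heating F2 with I2 in DMSO at 120 °C closes O1–C2 by oxa-Michael addition and dehydrogenates in the same flask to 20.

**Step 7.**
- Risk: methylenation may stall at the crowded ester carbonyl, and the aluminium Lewis acid or a slightly acidic work-up may hydrolyse the enol ether back to a ketone and a phenol.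
- Fallback: make the enol ether by addition and elimination, setting out from 10 and 5 and returning at 14. Wittig methylenation of 10 (Ph3PCH3Br, KOt-Bu, THF) gives 1,4-bis(benzyloxy)-2-ethenyl-5-methoxybenzene F3. Bromoetherification of F3 with NBS in the presence of 5 (CH2Cl2, −40 °C) gives racemic 1-bromo-2-{1-[2,5-bis(benzyloxy)-4-methoxyphenyl]-2-bromoethoxy}-3,4,5,6-tetramethoxybenzene F4; the phenol oxygen adds at the benzylic carbon, and the ring of 5 has no free position to be brominated. Dehydrobromination of F4 with KOt-Bu in THF at 0 °C gives 14.

**Step 9.**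
- Risk: acyl transfer at the doubly ortho-substituted carbonyl may be slow, and any adventitious proton source would set off addition of the carboxyl group or of selenol across the enol ether.
- Fallback: generate the same aroyl radical from an aldehyde, setting out from 14 and returning at 19. Bromine–lithium exchange on 14 (n-BuLi, THF, −78 °C), quenching with DMF and a neutral aqueous work-up gives 2-{[1-(2,5-bis(benzyloxy)-4-methoxyphenyl)ethenyl]oxy}-3,4,5,6-tetramethoxybenzaldehyde F5. Under thiol catalysis (tert-dodecanethiol, AIBN, benzene, 80 °C) a thiyl radical abstracts the formyl hydrogen of F5, the aroyl radical closes 6-endo as in step 10, and the thiol returns hydrogen to C2 to give 19. Its own weak point is reversible thiyl addition to the alkene, which can consume the catalyst.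

**Step 12.**
- Risk: dealkylation may go beyond the 5-methoxy group (the 6-methoxy group next to the boron-bound 5-oxygen and the 4'-methoxy group next to the 5'-oxygen are the likely sites), ring B may be C-benzylated if cation trapping is incomplete, and the hydroquinone may oxidise during work-up.
- Fallback: separate the two cleavages and finish under neutral conditions, setting out from 20 and returning at 21. Chelation-controlled demethylation of 20 with MgI2·OEt2 (toluene/Et2O, 70 °C) gives 2-[2,5-bis(benzyloxy)-4-methoxyphenyl]-5-hydroxy-6,7,8-trimethoxy-4H-chromen-4-one F6. Hydrogenolysis of F6 (H2, Pd/C, EtOAc/THF, rt) gives 21.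

## Further compounds

F1 | step 10 | 1-(2-hydroxy-3,4,5,6-tetramethoxyphenyl)ethan-1-one | CC(=O)c1c(O)c(OC)c(OC)c(OC)c1OC
F2 | step 10 | (E)-3-[2,5-bis(benzyloxy)-4-methoxyphenyl]-1-(2-hydroxy-3,4,5,6-tetramethoxyphenyl)prop-2-en-1-one | COc1cc(OCc2ccccc2)c(/C=C/C(=O)c2c(O)c(OC)c(OC)c(OC)c2OC)cc1OCc1ccccc1
F3 | step 7 | 1,4-bis(benzyloxy)-2-ethenyl-5-methoxybenzene | C=Cc1cc(OCc2ccccc2)c(OC)cc1OCc1ccccc1
F4 | step 7 | 1-bromo-2-{1-[2,5-bis(benzyloxy)-4-methoxyphenyl]-2-bromoethoxy}-3,4,5,6-tetramethoxybenzene (racemic) | COc1cc(OCc2ccccc2)c(C(CBr)Oc2c(Br)c(OC)c(OC)c(OC)c2OC)cc1OCc1ccccc1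
F5 | step 9 | 2-{[1-(2,5-bis(benzyloxy)-4-methoxyphenyl)ethenyl]oxy}-3,4,5,6-tetramethoxybenzaldehyde | O=Cc1c(OC)c(OC)c(OC)c(OC)c1OC(=C)c1cc(OCc2ccccc2)c(OC)cc1OCc1ccccc1
F6 | step 12 | 2-[2,5-bis(benzyloxy)-4-methoxyphenyl]-5-hydroxy-6,7,8-trimethoxy-4H-chromen-4-one | COc1cc(OCc2ccccc2)c(-c2cc(=O)c3c(O)c(OC)c(OC)c(OC)c3o2)cc1OCc1ccccc1
A1 | alternative 1 | 2-(2,5-dihydroxy-4-methoxyphenyl)-5,6,7,8-tetramethoxy-4H-chromen-4-one | COc1cc(O)c(-c2cc(=O)c3c(OC)c(OC)c(OC)c(OC)c3o2)cc1O
A2 | alternative 1 | 2-ethynyl-5,6,7,8-tetramethoxy-4H-chromen-4-one | C#Cc1cc(=O)c2c(OC)c(OC)c(OC)c(OC)c2o1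
A3 | alternative 1 | 4-methoxy-2-(trimethylsilyloxy)furan | COc1coc(O[Si](C)(C)C)c1
A4 | alternative 2 | 2-[2,5-bis(benzyloxy)-4-methoxyphenyl]-5,8-dihydroxy-6,7-dimethoxy-4H-chromen-4-one | COc1cc(OCc2ccccc2)c(-c2cc(=O)c3c(O)c(OC)c(OC)c(O)c3o2)cc1OCc1ccccc1
A5 | alternative 2 | 4-{6-[2,5-bis(benzyloxy)-4-methoxyphenyl]-4-oxo-4H-pyran-3-yl}-4-hydroxy-2,3-dimethoxycyclobut-2-en-1-one (racemic) | COC1=C(OC)C(O)(c2coc(cc2=O)-c2cc(OCc3ccccc3)c(OC)cc2OCc2ccccc2)C1=O
A6 | alternative 3 | 2-[2,5-bis(benzyloxy)-4-methoxyphenyl]-5,6,7,8-tetramethoxy-4H-chromen-4-one | COc1cc(OCc2ccccc2)c(-c2cc(=O)c3c(OC)c(OC)c(OC)c(OC)c3o2)cc1OCc1ccccc1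
A7 | alternative 3 | (Z)-3-[2,5-bis(benzyloxy)-4-methoxyphenyl]-3-(2,3,4,5-tetramethoxyphenoxy)prop-2-enoic acid | OC(=O)/C=C(\Oc1cc(OC)c(OC)c(OC)c1OC)c1cc(OCc2ccccc2)c(OC)cc1OCc1ccccc1
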